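The numbers in the tables were computed on assumed constants; noise was put on by code.

The reagent starts at the same charge in the noon and midnight runs, so these two runs differ in starting material.

| flask | starting material | reagent | time |
|---|---|---|---|
| noon | 200 mM | 400 mM |  |
| midnight | 300 mM | 400 mM |  |
| winter | 400 mM | 130 mM | 4.5 min |

| run | time / min | [target] / mM |
|---|---|---|
| noon run | 0.56 | 30.1 |
| noon run | 1.1 | 49.8 |
| noon run | 1.7 | 64.2 |
| noon run | 2.2 | 74.8 |
| noon run | 2.8 | 82.2 |
| noon run | 3.4 | 88.4 |
| noon run | 3.9 | 91.4 |
| noon run | 4.5 | 94.6 |
| midnight run | 0.56 | 43.2 |
| midnight run | 1.1 | 69.0 |
| midnight run | 1.7 | 90.8 |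
| midnight run | 2.2 | 102.3 |
| midnight run | 2.8 | 112.9 |
| midnight run | 3.4 | 120.3 |
| midnight run | 3.9 | 123.9 |
| midnight run | 4.5 | 127.0 |

(each reading ± 0.6 mM)

1. apparent order in [starting material] of the starting rate, round the charge of the noon run (the rate where two percent of its starting material have turned into target) (one fixed amount of target, the same in the runs compared)
2. target in the winter run at 4.5 min, as a share of the starting material charged

- Overall: starting material + reagent -> target.
- Constant volume, constant temperature.
- An order is taken over about fifteen percent of the charge, up and down.

I read the noon run as a ladder of rates, fastest first: 53.8 mM min⁻¹ up to the first reading, 12.3 mM min⁻¹ between 2.2 min and 2.8 min, and 5.33 mM min⁻¹ over the last interval. The top rung is the one that speaks to the starting rate, so I freeze it as the per-charge rate: target at the first reading, divided by that time and by the starting material charged, 0.269 min⁻¹ for the noon run. The midnight run reads 0.257 min⁻¹.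

Taken at face value, these readings give an order of 0.891. But the midnight run has made 43.2 mM by then and the noon run 30.1 mM, more target and so, by the overall equation, more reagent used, whereas the question compares the runs at one amount of target. I therefore commit to order one. In the winter run the reagent is the limiting reagent, 130 mM against 400 mM of starting material, which caps target at 32.5% of the charge. Both earlier runs start at one reagent charge, so I give no winter figure of my own.

The forecast says 0.85 and 15.3%, calling the order “slightly below first order, which hints at mild saturation”.

The flask gives an order of 1.0, with the midnight rate 1.5 times the noon rate at one amount of target, and 7.81% in the winter run at 4.5 min.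

    starting material + 2 reagent → target + reagent (1.992 L² mol⁻² min⁻¹)
    target → decomposed product (0.06840 min⁻¹)
    starting material → decomposed substrate (0.04230 min⁻¹)

The rate carries the square of the reagent, so the noon per-charge rate, an average over the first 0.56 min and not a starting value, scaled by the squared ratio of reagent charges gives 0.02839 min⁻¹. That is lower than the start of the winter run, which is the first constant times the squared reagent charge, 0.03366 min⁻¹. The winter run's average over 4.5 min is 0.01736 min⁻¹.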